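**Retrosynthetic overview**

1. The target is two trans-2-aryl-3-aryl-2,3-dihydrobenzofurans joined by the C3–C4′ bond: the formyl-bearing unit (benzo ring A, dihydrofuran ring B; O1, C2, C3) and the primed unit (benzo ring C, dihydrofuran ring D; O1′, C2′, C3′, C3a′, C7a′).
2. Late simplifications: the five phenols are carried as four methyl ethers and one 4-methoxybenzyl (PMB) ether, CHO as C5–Br, and rings B and D as their cis isomers, which acid equilibrates to trans by reversible C2–O1 and C2′–O1′ ionisation.
3. Ring D, the last ring, is cut at C2′–C3′: stereoselective 1,5 C–H insertion of a diaryl rhodium carbene at C3′ into the O1′–CH2–aryl group of a PMB ether. The enabling feature is that C2′ is a benzylic carbon bound to O1′ and to a 4-oxygenated aryl ring (a hydridic C–H, five atoms from C3′), while C3′ carries only aryl groups (ring C and the 3,5-dioxygenated ring) and so maps onto a diaryl carbene.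
4. The carbene precursor, a diaryl ketone hydrazone, comes from ring C by ortho-iodination, iodine–lithium exchange and a Weinreb ketone synthesis; of the two PMB ethers on ring C one supplies C2′ and the other is a protecting group.
5. Ring B is made first in the same way from 5-bromo-2-hydroxybenzonitrile, PMB chloride and a ring C Grignard reagent. Order of ring closure: ring B (step 5), then ring D (step 9); rings A and C and the three pendant aryl rings are bought as benzenes.

Key step: step 9

Assumption: Rh2(R-PTAD)4, dirhodium tetrakis[(R)-(adamantan-1-yl)(phthalimido)acetate], is taken to give the (3R) and (3′R) centres; if its sense of induction is the opposite, the catalyst with the (S) ligand is used in steps 5 and 9 and nothing else changes.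

**Route**

Step 1
Reactants: 1 5-bromo-2-hydroxybenzonitrile; 2 4-methoxybenzyl chloride
Product: 3 5-bromo-2-[(4-methoxyphenyl)methoxy]benzonitrile
Conditions: K2CO3, DMF, 60 °C
Reagents that add atoms: none
Why: Williamson ether synthesis, in which the phenoxide of 1 (made more acidic by the ortho nitrile) should displace chloride from the benzylic chloride 2 in an SN2 reaction while the nitrile and the aryl bromide are inert to K2CO3.

Step 2
Reactants: 4 5-bromobenzene-1,3-diol; 2 4-methoxybenzyl chloride (2.2 equiv)
Product: 5 1-bromo-3,5-bis[(4-methoxyphenyl)methoxy]benzene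
Conditions: K2CO3, DMF, 60 °C
Reagents that add atoms: none
Why: Twofold Williamson ether synthesis on both phenoxides of the symmetric resorcinol 4 should give the bis-ether, O-alkylation being favoured over C-alkylation in a polar aprotic solvent.

Step 3
Reactants: 5 1-bromo-3,5-bis[(4-methoxyphenyl)methoxy]benzene; 3 5-bromo-2-[(4-methoxyphenyl)methoxy]benzonitrile
Product: 8 {5-bromo-2-[(4-methoxyphenyl)methoxy]phenyl}{3,5-bis[(4-methoxyphenyl)methoxy]phenyl}methanone, via arylmagnesium bromide 6 (not isolated), via N-bromomagnesio ketimine 7 (not isolated)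
Conditions: 5, Mg, I2 (cat.), THF, 50 °C; then 3, THF, 60 °C; then 2 M aq. HCl, rt
Reagents that add atoms: water, O
Why: Grignard addition to a nitrile stops at the N-magnesio ketimine 7, so that no tertiary carbinol can form, and dilute aqueous acid then hydrolyses the ketimine to the benzophenone while the aryl bromide of 3 (inert to the arylmagnesium reagent) and the three aryl PMB ethers (stable to cold dilute acid) survive.

Step 4
Reactants: 8 {5-bromo-2-[(4-methoxyphenyl)methoxy]phenyl}{3,5-bis[(4-methoxyphenyl)methoxy]phenyl}methanone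
Product: 9 hydrazone of ketone 8 (E/Z mixture)
Conditions: N2H4·H2O (10 equiv), AcOH (cat.), EtOH, 80 °C
Reagents that add atoms: hydrazine hydrate, NN.O
Why: Hydrazone formation by acid-catalysed condensation should be uneventful at a benzophenone with a single ortho substituent, and the E/Z mixture does not matter because both isomers give the same diazo compound.

Step 5
Reactants: 9 hydrazone of ketone 8
Product: 11 (2S,3R)-5-bromo-3-{3,5-bis[(4-methoxyphenyl)methoxy]phenyl}-2-(4-methoxyphenyl)-2,3-dihydro-1-benzofuran (cis ring B), via diazo compound 10 (not isolated)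
Conditions: MnO2 (8 equiv), CH2Cl2, 0 °C, filtration; Rh2(R-PTAD)4 (1 mol %), CH2Cl2, 0 °C
Reagents that add atoms: none
Why: MnO2 dehydrogenates the hydrazone to diaryldiazomethane 10, and its rhodium carbene should undergo the known enantioselective intramolecular 1,5 C–H insertion of donor/donor carbenes into a benzyl aryl ether, which forms C2–C3 in a concerted step, gives the cis ring and sets C3 (and with it C2) by catalyst control, the two PMB ethers on ring C being meta to the carbene carbon and out of reach.

Step 6
Reactants: 11 cis-dihydrobenzofuran from step 5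
Product: 12 (2S,3S)-5-bromo-3-{2-iodo-3,5-bis[(4-methoxyphenyl)methoxy]phenyl}-2-(4-methoxyphenyl)-2,3-dihydro-1-benzofuran (cis ring B)
Conditions: N-iodosuccinimide (1.05 equiv), MeCN, rt, dark
Reagents that add atoms: N-iodosuccinimide, O=C1CCC(=O)N1I
Why: Electrophilic aromatic iodination should take place on the most electron-rich ring C at the position para to one alkoxy group and ortho to the other (the two such positions are equivalent by rotation about the C3–aryl bond), not between the two alkoxy groups and not on the less activated anisole-type rings, and the neutral conditions leave the acid-labile cis ring B and the PMB ethers untouched.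

Step 7
Reactants: 12 aryl iodide from step 6; 13 N,3,5-trimethoxy-N-methylbenzamide
Product: 15 {2-[(2S,3R)-5-bromo-2-(4-methoxyphenyl)-2,3-dihydro-1-benzofuran-3-yl]-4,6-bis[(4-methoxyphenyl)methoxy]phenyl}(3,5-dimethoxyphenyl)methanone, via aryllithium 14 (not isolated)
Conditions: n-BuLi (1.05 equiv), THF, −78 °C; 13, −78 to 0 °C; H2O
Reagents that add atoms: none
Why: Iodine–lithium exchange is far faster than bromine–lithium exchange at −78 °C, so only the iodide should be metalated, and in the Weinreb ketone synthesis the chelated tetrahedral adduct survives until the quench, so that addition stops at the ketone.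

Step 8
Reactants: 15 diaryl ketone from step 7
Product: 16 hydrazone of ketone 15 (E/Z mixture)
Conditions: N2H4·H2O (30 equiv), AcOH (cat.), n-BuOH, 120 °C, sealed tube
Reagents that add atoms: hydrazine hydrate, NN.O
Why: Hydrazone formation at this benzophenone with two ortho substituents on one ring needs forcing conditions (large excess of hydrazine, acid catalysis, sealed tube), under which the aryl bromide, the ethers and the cis ring B are stable, and no strong base is present that could start a Wolff–Kishner reduction.

Step 9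
Reactants: 16 hydrazone of ketone 15
Product: 18 (2S,3R)-5-bromo-3-{(2S,3R)-3-(3,5-dimethoxyphenyl)-2-(4-methoxyphenyl)-6-[(4-methoxyphenyl)methoxy]-2,3-dihydro-1-benzofuran-4-yl}-2-(4-methoxyphenyl)-2,3-dihydro-1-benzofuran (rings B and D both cis), via diazo compound 17 (not isolated)
Conditions: MnO2 (10 equiv), CH2Cl2, 0 °C, filtration; slow addition to Rh2(R-PTAD)4 (2 mol %), CH2Cl2, 0 °C to rt
Reagents that add atoms: none
Why: MnO2 dehydrogenates hydrazone 16 to diaryldiazomethane 17, the chiral dirhodium tetracarboxylate (both rhodium atoms divalent) expels N2 to give a donor/donor carbene at C3′, and this carbene inserts into one of the two diastereotopic C–H bonds of the O1′–CH2–aryl group through a concerted, hydride-transfer-like three-centre transition state that forms the C2′–C3′ bond. The closest known reaction type is the enantioselective intramolecular C–H insertion of diaryl rhodium carbenes into benzyl aryl ethers to cis-2,3-diaryl-2,3-dihydrobenzofurans, already used in step 5, here at a carbene flanked by two ortho substituents and next to a stereogenic neighbour. Ring D closes by 1,5 insertion, that is by making the C2′–C3′ bond of a five-membered ring whose C3′–C3a′, C3a′–C7a′, C7a′–O1′ and O1′–C2′ bonds are already in place. C3′ is set by the catalyst, which differentiates the two faces of the carbene and is expected to dominate over the C2 and C3 centres, and C2′ is set relative to C3′ by the concerted mechanism, which places the two aryl groups cis (step 11 turns C2′ to trans without touching C3′). The step needs site selectivity, face selectivity and insertion in preference to azine formation: the OCH2 group on O1′ is the only activated C–H bond within reach, because the second PMB ether is para to the carbene carbon, C3–H is only four atoms away, and the tertiary, equally activated C2–H of ring B points to the face opposite to ring C as long as ring B is cis, so that its insertion would need a trans-fused bicyclo[3.3.0] system, which is why ring B is kept cis up to this step. Azine formation is held back by slow addition of the diazo solution to the catalyst at low temperature.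

Step 10
Reactants: 18 bis-dihydrobenzofuran bromide from step 9
Product: 20 (2S,3R)-3-{(2S,3R)-3-(3,5-dimethoxyphenyl)-2-(4-methoxyphenyl)-6-[(4-methoxyphenyl)methoxy]-2,3-dihydro-1-benzofuran-4-yl}-2-(4-methoxyphenyl)-2,3-dihydro-1-benzofuran-5-carbaldehyde, via aryllithium 19 (not isolated)
Conditions: n-BuLi (1.1 equiv), THF, −78 °C; DMF, −78 °C to rt; H2O
Reagents that add atoms: N,N-dimethylformamide, CN(C)C=O
Why: Bromine–lithium exchange followed by formylation of the aryllithium with DMF (Bouveault aldehyde synthesis) should turn the only halogen into the aldehyde, since the hemiaminal alkoxide protects the product from a second addition until the aqueous quench and the substrate holds only ethers.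

Step 11
Reactants: 20 cis,cis aldehyde from step 10
Product: 21 (2R,3R)-3-[(2R,3R)-3-(3,5-dimethoxyphenyl)-6-hydroxy-2-(4-methoxyphenyl)-2,3-dihydro-1-benzofuran-4-yl]-2-(4-methoxyphenyl)-2,3-dihydro-1-benzofuran-5-carbaldehyde (rings B and D both trans)
Conditions: TFA (20% v/v), pentamethylbenzene (5 equiv), CH2Cl2, 0 °C to rt
Reagents that add atoms: none
Why: Acidolysis, in which TFA ionises C2–O1 and C2′–O1′ to 4-methoxybenzylic cations that reclose (SN1 ring opening and ring closure) to the thermodynamically preferred trans rings while C3 and C3′, which are not part of the ionising bonds, keep their configuration, and the same acid cleaves the aryl PMB ether, whose benzyl cation is trapped by pentamethylbenzene in a Friedel–Crafts alkylation.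

Step 12
Reactants: 21 all-trans tetramethyl ether from step 11
Product: 22 (2R,3R)-3-[(2R,3R)-3-(3,5-dihydroxyphenyl)-6-hydroxy-2-(4-hydroxyphenyl)-2,3-dihydro-1-benzofuran-4-yl]-2-(4-hydroxyphenyl)-2,3-dihydro-1-benzofuran-5-carbaldehyde (target)
Conditions: BBr3 (12 equiv), CH2Cl2, −78 °C to rt; then H2O
Reagents that add atoms: none
Why: Lewis acid ether cleavage, in which BBr3 complexes each aryl methyl ether and bromide attacks the methyl carbon, should remove all four methyl groups, while the aldehyde is returned from its boron adduct on aqueous work-up and the two trans rings, being the thermodynamic isomers, are not changed by any reversible ionisation.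

**Compound list**

1 | 5-bromo-2-hydroxybenzonitrile | N#Cc1cc(Br)ccc1O | starting material
2 | 4-methoxybenzyl chloride | COc1ccc(CCl)cc1 | starting material
3 | 5-bromo-2-[(4-methoxyphenyl)methoxy]benzonitrile | N#Cc1cc(Br)ccc1OCc1ccc(OC)cc1 | intermediate
4 | 5-bromobenzene-1,3-diol | Oc1cc(O)cc(Br)c1 | starting material
5 | 1-bromo-3,5-bis[(4-methoxyphenyl)methoxy]benzene | COc1ccc(COc2cc(Br)cc(OCc3ccc(OC)cc3)c2)cc1 | intermediate
6 | {3,5-bis[(4-methoxyphenyl)methoxy]phenyl}magnesium bromide | COc1ccc(COc2cc([Mg]Br)cc(OCc3ccc(OC)cc3)c2)cc1 | intermediate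
7 | N-bromomagnesio ketimine of ketone 8 | Br[Mg]N=C(c1cc(OCc2ccc(OC)cc2)cc(OCc2ccc(OC)cc2)c1)c1cc(Br)ccc1OCc1ccc(OC)cc1 | intermediate
8 | {5-bromo-2-[(4-methoxyphenyl)methoxy]phenyl}{3,5-bis[(4-methoxyphenyl)methoxy]phenyl}methanone | O=C(c1cc(OCc2ccc(OC)cc2)cc(OCc2ccc(OC)cc2)c1)c1cc(Br)ccc1OCc1ccc(OC)cc1 | intermediate
9 | hydrazone of ketone 8 (E/Z mixture) | NN=C(c1cc(OCc2ccc(OC)cc2)cc(OCc2ccc(OC)cc2)c1)c1cc(Br)ccc1OCc1ccc(OC)cc1 | intermediate
10 | 4-bromo-2-(diazo{3,5-bis[(4-methoxyphenyl)methoxy]phenyl}methyl)-1-[(4-methoxyphenyl)methoxy]benzene | [N-]=[N+]=C(c1cc(OCc2ccc(OC)cc2)cc(OCc2ccc(OC)cc2)c1)c1cc(Br)ccc1OCc1ccc(OC)cc1 | intermediate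
11 | (2S,3R)-5-bromo-3-{3,5-bis[(4-methoxyphenyl)methoxy]phenyl}-2-(4-methoxyphenyl)-2,3-dihydro-1-benzofuran (cis) | Brc1ccc2c(c1)[C@@H](c1cc(OCc3ccc(OC)cc3)cc(OCc3ccc(OC)cc3)c1)[C@@H](c1ccc(OC)cc1)O2 | intermediate
12 | (2S,3S)-5-bromo-3-{2-iodo-3,5-bis[(4-methoxyphenyl)methoxy]phenyl}-2-(4-methoxyphenyl)-2,3-dihydro-1-benzofuran (cis; same spatial arrangement as 11, the C3 descriptor changes only because iodine changes the priorities) | Brc1ccc2c(c1)[C@@H](c1cc(OCc3ccc(OC)cc3)cc(OCc3ccc(OC)cc3)c1I)[C@@H](c1ccc(OC)cc1)O2 | intermediate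
13 | N,3,5-trimethoxy-N-methylbenzamide | CON(C)C(=O)c1cc(OC)cc(OC)c1 | starting material
14 | aryllithium: 12 with lithium in place of iodine | Brc1ccc2c(c1)[C@@H](c1cc(OCc3ccc(OC)cc3)cc(OCc3ccc(OC)cc3)c1[Li])[C@@H](c1ccc(OC)cc1)O2 | intermediate
15 | {2-[(2S,3R)-5-bromo-2-(4-methoxyphenyl)-2,3-dihydro-1-benzofuran-3-yl]-4,6-bis[(4-methoxyphenyl)methoxy]phenyl}(3,5-dimethoxyphenyl)methanone | Brc1ccc2c(c1)[C@@H](c1cc(OCc3ccc(OC)cc3)cc(OCc3ccc(OC)cc3)c1C(=O)c1cc(OC)cc(OC)c1)[C@@H](c1ccc(OC)cc1)O2 | intermediate
16 | hydrazone of ketone 15 (E/Z mixture) | Brc1ccc2c(c1)[C@@H](c1cc(OCc3ccc(OC)cc3)cc(OCc3ccc(OC)cc3)c1C(=NN)c1cc(OC)cc(OC)c1)[C@@H](c1ccc(OC)cc1)O2 | intermediate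
17 | diazo compound from 16 (C=N2 in place of C=N–NH2) | Brc1ccc2c(c1)[C@@H](c1cc(OCc3ccc(OC)cc3)cc(OCc3ccc(OC)cc3)c1C(=[N+]=[N-])c1cc(OC)cc(OC)c1)[C@@H](c1ccc(OC)cc1)O2 | intermediate
18 | (2S,3R)-5-bromo-3-{(2S,3R)-3-(3,5-dimethoxyphenyl)-2-(4-methoxyphenyl)-6-[(4-methoxyphenyl)methoxy]-2,3-dihydro-1-benzofuran-4-yl}-2-(4-methoxyphenyl)-2,3-dihydro-1-benzofuran (both rings cis) | Brc1ccc2c(c1)[C@@H](c1cc(OCc3ccc(OC)cc3)cc3c1[C@@H](c1cc(OC)cc(OC)c1)[C@@H](c1ccc(OC)cc1)O3)[C@@H](c1ccc(OC)cc1)O2 | intermediate
19 | aryllithium: 18 with lithium in place of bromine | [Li]c1ccc2c(c1)[C@@H](c1cc(OCc3ccc(OC)cc3)cc3c1[C@@H](c1cc(OC)cc(OC)c1)[C@@H](c1ccc(OC)cc1)O3)[C@@H](c1ccc(OC)cc1)O2 | intermediate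
20 | (2S,3R)-3-{(2S,3R)-3-(3,5-dimethoxyphenyl)-2-(4-methoxyphenyl)-6-[(4-methoxyphenyl)methoxy]-2,3-dihydro-1-benzofuran-4-yl}-2-(4-methoxyphenyl)-2,3-dihydro-1-benzofuran-5-carbaldehyde (both rings cis) | O=Cc1ccc2c(c1)[C@@H](c1cc(OCc3ccc(OC)cc3)cc3c1[C@@H](c1cc(OC)cc(OC)c1)[C@@H](c1ccc(OC)cc1)O3)[C@@H](c1ccc(OC)cc1)O2 | intermediate
21 | (2R,3R)-3-[(2R,3R)-3-(3,5-dimethoxyphenyl)-6-hydroxy-2-(4-methoxyphenyl)-2,3-dihydro-1-benzofuran-4-yl]-2-(4-methoxyphenyl)-2,3-dihydro-1-benzofuran-5-carbaldehyde (both rings trans) | O=Cc1ccc2c(c1)[C@@H](c1cc(O)cc3c1[C@@H](c1cc(OC)cc(OC)c1)[C@H](c1ccc(OC)cc1)O3)[C@H](c1ccc(OC)cc1)O2 | intermediate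
22 | (2R,3R)-3-[(2R,3R)-3-(3,5-dihydroxyphenyl)-6-hydroxy-2-(4-hydroxyphenyl)-2,3-dihydro-1-benzofuran-4-yl]-2-(4-hydroxyphenyl)-2,3-dihydro-1-benzofuran-5-carbaldehyde | O=Cc1ccc2c(c1)[C@@H](c1cc(O)cc3c1[C@@H](c1cc(O)cc(O)c1)[C@H](c1ccc(O)cc1)O3)[C@H](c1ccc(O)cc1)O2 | target

**Step count and risks**

Total step count: 12. Longest linear sequence: 11 steps (steps 1 and 3 to 12, from 1 to 22); step 2 is a one-step branch.

Steps most likely to fail:

Step 9 (key step). The insertion may be slow at a carbene flanked by two ortho substituents, so that azine formation and carbene dimerisation take over, or the C2 and C3 centres may oppose the catalyst (mismatched pair) and lower the face selectivity. The fallback sets out from 15 and closes ring D by carbanion chemistry instead of carbene chemistry. Deprotonation of the O1′–CH2 group with LiN(i-Pr)2 (THF, −78 °C) and intramolecular addition of the benzylic carbanion to the ketone should give the 3′-hydroxy ring D carbinol F1. Ionic hydrogenation of this diaryl carbinol (Et3SiH, BF3·OEt2, CH2Cl2, −78 °C), with hydride delivered to the benzylic cation anti to the C2′ aryl group, should give the cis ring D in both absolute senses. Because ring B is homochiral, these are two separable diastereomers, 18 and the (2′R,3′S)-cis diastereomer of 18 F2. The fallback comes back to the route at 18.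

Step 8. Condensation at the hindered carbonyl may stop short or end in azine. The fallback sets out from 12 and makes the C=N bond by carbon–carbon bond formation at a linear nitrile instead of by condensation. Aryllithium 14 (n-BuLi, THF, −78 °C) adds to 3,5-dimethoxybenzonitrile to give the N-lithio ketimine F3, and electrophilic N-amination of this anion with Ph2P(O)ONH2 should give the hydrazone directly. The fallback comes back to the route at 16.

Step 11. The acid treatment may erode C3 or C3′ through loss of a proton from the ring-opened cation (triarylethene formation and reprotonation), or the benzyl cation or the protonated aldehyde may alkylate the electron-rich rings. The fallback sets out from 20 and moves the equilibration to the free phenol stage, where it runs by a different mechanism. Global deprotection (BBr3, pentamethylbenzene, CH2Cl2, −78 to 0 °C) should give the cis,cis-pentaphenol F4, together with any partly epimerised material. Mild base (K2CO3, MeOH, rt) should then open each ring by 1,6-elimination of the ring phenoxide from the 4-hydroxyphenyl phenoxide to a para-quinone methide and reclose it by oxa-Michael addition to the trans ring. The fallback comes back to the route at 22.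

Further compounds
F1 | step 9 | 3′-hydroxy ring D carbinol: (2S,3R)-5-bromo-3-{3-(3,5-dimethoxyphenyl)-3-hydroxy-2-(4-methoxyphenyl)-6-[(4-methoxyphenyl)methoxy]-2,3-dihydro-1-benzofuran-4-yl}-2-(4-methoxyphenyl)-2,3-dihydro-1-benzofuran (mixture at C2′ and C3′) | Brc1ccc2c(c1)[C@@H](c1cc(OCc3ccc(OC)cc3)cc3c1C(O)(c1cc(OC)cc(OC)c1)C(c1ccc(OC)cc1)O3)[C@@H](c1ccc(OC)cc1)O2
F2 | step 9 | (2′R,3′S)-cis diastereomer of 18: (2S,3R)-5-bromo-3-{(2R,3S)-3-(3,5-dimethoxyphenyl)-2-(4-methoxyphenyl)-6-[(4-methoxyphenyl)methoxy]-2,3-dihydro-1-benzofuran-4-yl}-2-(4-methoxyphenyl)-2,3-dihydro-1-benzofuran | Brc1ccc2c(c1)[C@@H](c1cc(OCc3ccc(OC)cc3)cc3c1[C@H](c1cc(OC)cc(OC)c1)[C@H](c1ccc(OC)cc1)O3)[C@@H](c1ccc(OC)cc1)O2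
F3 | step 8 | N-lithio ketimine: lithium ({2-[(2S,3R)-5-bromo-2-(4-methoxyphenyl)-2,3-dihydro-1-benzofuran-3-yl]-4,6-bis[(4-methoxyphenyl)methoxy]phenyl}(3,5-dimethoxyphenyl)methylidene)azanide | Brc1ccc2c(c1)[C@@H](c1cc(OCc3ccc(OC)cc3)cc(OCc3ccc(OC)cc3)c1C(=N[Li])c1cc(OC)cc(OC)c1)[C@@H](c1ccc(OC)cc1)O2
F4 | step 11 | cis,cis-pentaphenol: (2S,3R)-3-[(2S,3R)-3-(3,5-dihydroxyphenyl)-6-hydroxy-2-(4-hydroxyphenyl)-2,3-dihydro-1-benzofuran-4-yl]-2-(4-hydroxyphenyl)-2,3-dihydro-1-benzofuran-5-carbaldehyde | O=Cc1ccc2c(c1)[C@@H](c1cc(O)cc3c1[C@@H](c1cc(O)cc(O)c1)[C@@H](c1ccc(O)cc1)O3)[C@@H](c1ccc(O)cc1)O2
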